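**Strategy.** The route rests on a [3+3] annulation that builds ring B (C5–C10, labdane numbering) of the decalin onto a chlorinated ring A. A monocyclic ketone carries its C5 carbonyl and a C9 alkynoate on the quaternary C10; a 1,3-bis(phosphoryl)acetone supplies C6–C7–C8. In one operation a phosphonate carbanion adds to the ynoate (C8–C9) and the second phosphonate olefinates the ketone (C5=C6), giving a cross-conjugated dienone. The step exploits the 1,3-relationship of C5 and C9 across C10 and the oxygen at C7 between C6 and C8. The surviving C8 phosphonate later installs the exocyclic methylene, and one reduction sets C5 and C9.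

Key step: step 10

Remark on numbering: labdane numbering is used throughout (ring A = C1–C5 and C10; ring B = C5–C10; C17 = methylene carbon on C8; C11–C12 = side chain; C13–C16 = imide carbons); α is the face opposite to the C10 methyl group.
Remark on the chemistry: the sense of induction in steps 1, 5 and 17 is assigned by analogy with the usual behaviour of these catalyst, ligand and auxiliary classes, and bisphosphonate 14 is taken as a purchasable known reagent.

Step 1
Reactants: 1 2,6,6-trimethylcyclohex-2-ene-1,4-dione (4-oxoisophorone)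
Product: 2 (4R)-4-hydroxy-2,6,6-trimethylcyclohex-2-en-1-one
Conditions: RuCl(p-cymene)[(R,R)-TsDPEN] (1 mol %), HCO2H/Et3N (5:2), CH2Cl2, 25 °C
Reagents that add atoms: none
Why: Noyori-type asymmetric transfer hydrogenation should reduce only the less hindered C4 carbonyl, and the catalyst, which reads the vinyl flank like an aryl group, should set the carbinol carbon (the later C2) as R.

Step 2
Reactants: 2 (4R)-4-hydroxy-2,6,6-trimethylcyclohex-2-en-1-one
Product: 3 (4S)-4-hydroxy-2,2,6-trimethylcyclohexan-1-one, both C6 epimers (carbinol unchanged in space, the descriptor changes by the priority rules only)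
Conditions: H2 (1 atm), Pd/C, EtOAc, 25 °C
Reagents that add atoms: none
Why: Heterogeneous hydrogenation saturates only the enone C=C bond, and the methyl-bearing centre it creates need not be controlled because it is enolized in step 4.

Step 3
Reactants: 3 (4S)-4-hydroxy-2,2,6-trimethylcyclohexan-1-one
Product: 4 (4R)-4-chloro-2,2,6-trimethylcyclohexan-1-one, both C6 epimers
Conditions: PPh3, N-chlorosuccinimide, THF, 0 to 25 °C
Reagents that add atoms: N-chlorosuccinimide O=C1CCC(=O)N1Cl
Why: The Appel-type chlorination proceeds through an alkoxyphosphonium ion that chloride displaces by SN2 with inversion at the unhindered carbinol carbon, which fixes the configuration of the later C2 chloride.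

Step 4
Reactants: 4 (4R)-4-chloro-2,2,6-trimethylcyclohexan-1-one
Product: 6 prop-2-en-1-yl (4R)-4-chloro-2,6,6-trimethylcyclohex-1-en-1-yl carbonate, via lithium enolate 5 (not isolated)
Conditions: LiN(SiMe3)2, THF, −78 °C; then allyl chloroformate, −78 to 0 °C
Reagents that add atoms: allyl chloroformate C=CCOC(=O)Cl
Why: Only one α-carbon bears hydrogen, so enolization is regiospecific, and the hard chloroformate acylates the hindered tetrasubstituted enolate on oxygen (enol carbonate formation) at a temperature at which displacement of the remote chloride should not compete.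

Step 5
Reactants: 6 prop-2-en-1-yl (4R)-4-chloro-2,6,6-trimethylcyclohex-1-en-1-yl carbonate
Product: 7 (2S,4S)-4-chloro-2,6,6-trimethyl-2-(prop-2-en-1-yl)cyclohexan-1-one
Conditions: Pd2(dba)3 (2.5 mol %), (R)-t-BuPHOX (6 mol %), THF, 25 °C
Reagents that add atoms: none
Why: Decarboxylative asymmetric allylic alkylation (Tsuji–Trost type) recombines the prochiral enolate and the allyl unit on palladium, and the phosphinooxazoline ligand, not the remote chloride, should decide the face on which the quaternary centre (the later C10) is formed.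

Step 6
Reactants: 7 (2S,4S)-4-chloro-2,6,6-trimethyl-2-(prop-2-en-1-yl)cyclohexan-1-one
Product: 8 (2R,4S)-4-chloro-2,6,6-trimethyl-2-[(1E)-prop-1-en-1-yl]cyclohexan-1-one (descriptor at C2 changes by the priority rules only)
Conditions: RuHCl(CO)(PPh3)3 (3 mol %), toluene, 80 °C
Reagents that add atoms: none
Why: Ruthenium hydride catalysed alkene isomerization (hydrometalation and β-hydride elimination) moves the terminal double bond by one position to the more substituted E-alkene, where the quaternary carbon stops further migration.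

Step 7
Reactants: 8 (2R,4S)-4-chloro-2,6,6-trimethyl-2-[(1E)-prop-1-en-1-yl]cyclohexan-1-one
Product: 10 (1R,5S)-5-chloro-1,3,3-trimethyl-2-oxocyclohexane-1-carbaldehyde, via secondary ozonide 9 (not isolated)
Conditions: O3, CH2Cl2, −78 °C; then PPh3, −78 to 25 °C
Reagents that add atoms: ozone [O-][O+]=O
Why: Ozonolysis with reductive work-up cleaves the only alkene to the non-enolizable aldehyde whose carbon becomes C9, without touching the ketone or the chloride.

Step 8
Reactants: 10 (1R,5S)-5-chloro-1,3,3-trimethyl-2-oxocyclohexane-1-carbaldehyde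
Product: 11 (2R,4S)-4-chloro-2-(2,2-dibromoethenyl)-2,6,6-trimethylcyclohexan-1-one
Conditions: CBr4, PPh3, CH2Cl2, 0 °C
Reagents that add atoms: carbon tetrabromide BrC(Br)(Br)Br
Why: The first stage of the Corey–Fuchs reaction is a Wittig-type olefination by the neutral dibromomethylene ylide, which should select the aldehyde over the doubly hindered ketone and avoids bases that could deformylate the β-keto aldehyde.

Step 9
Reactants: 11 (2R,4S)-4-chloro-2-(2,2-dibromoethenyl)-2,6,6-trimethylcyclohexan-1-one
Product: 13 tert-butyl 3-[(1R,5S)-5-chloro-1,3,3-trimethyl-2-oxocyclohexyl]prop-2-ynoate, via lithium acetylide 12 (not isolated)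
Conditions: n-BuLi (2.1 equiv), THF, −78 °C; then di-tert-butyl dicarbonate, −78 to 0 °C
Reagents that add atoms: di-tert-butyl dicarbonate CC(C)(C)OC(=O)OC(=O)OC(C)(C)C
Why: Bromine–lithium exchange and Fritsch–Buttenberg–Wiechell rearrangement (second stage of the Corey–Fuchs reaction) give the lithium acetylide, which the dicarbonate acylates on carbon while the non-enolizable ketone between two quaternary carbons should stay untouched at −78 °C.

Step 10
Reactants: 13 tert-butyl 3-[(1R,5S)-5-chloro-1,3,3-trimethyl-2-oxocyclohexyl]prop-2-ynoate; 14 tetraethyl (2-oxopropane-1,3-diyl)bis(phosphonate)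
Product: 16 tert-butyl 2-[(7S,8aS)-7-chloro-2-(diethoxyphosphoryl)-5,5,8a-trimethyl-3-oxo-3,5,6,7,8,8a-hexahydronaphthalen-1-yl]acetate (ring B dienone with C5=C6 and C8=C9), via open-chain Michael adduct 15 (not isolated)
Conditions: NaH (2.5 equiv), THF, 0 to 65 °C
Reagents that add atoms: none
Why: The sodium salt of 14 adds in conjugate fashion to C9 of the alkynoate (intermolecular Michael addition, C8–C9), and in the doubly deprotonated adduct 15 the second phosphonate carbanion (C6) attacks the C5 ketone and the oxyanion expels diethyl phosphate (intramolecular Horner–Wadsworth–Emmons olefination, C5=C6), after which tautomerization should give the cross-conjugated dienone. The closest known reaction type is the tandem Michael addition and intramolecular Horner–Wadsworth–Emmons annulation of β-keto phosphonates that leads to cyclohexenones. Ring B closes by 6-exo-trig addition of the phosphonate carbanion to the carbonyl group, and loss of phosphate makes the closure irreversible. No stereocentre is created, because C5 and C9 leave the step as sp2 carbons on purpose and are both set in step 11, while C2 and C10 are untouched. The step needs conjugate addition to precede carbonyl attack and needs the anion to close onto C5 instead of lactonizing through the enolate oxygen, which the shielded, non-enolizable ketone and the tert-butyl ester should secure. The alkene geometry in 15 does not matter, since C8 is a freely rotating sp3 link, so all isomers should converge on 16.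

Step 11
Reactants: 16 tert-butyl 2-[(7S,8aS)-7-chloro-2-(diethoxyphosphoryl)-5,5,8a-trimethyl-3-oxo-3,5,6,7,8,8a-hexahydronaphthalen-1-yl]acetate
Product: 17 tert-butyl 2-[(1R,4aS,7S,8aS)-7-chloro-2-(diethoxyphosphoryl)-5,5,8a-trimethyl-3-oxodecahydronaphthalen-1-yl]acetate (trans-decalin, 5α-H, 9α-H, phosphonate-bearing C8 unassigned)
Conditions: Mn(dpm)3 (10 mol %), PhSiH3 (4 equiv), i-PrOH/CH2Cl2, 25 °C, degassed
Reagents that add atoms: none
Why: Manganese hydride hydrogen-atom-transfer conjugate reduction saturates both enone double bonds, and hydrogen should reach C5 and C9 from the α face, away from the axial methyl groups on C10 and C4, which gives the trans-decalin with the equatorial C9 side chain while the epimerizable C8 centre is of no consequence.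

Step 12
Reactants: 17 tert-butyl 2-[(1R,4aS,7S,8aS)-7-chloro-2-(diethoxyphosphoryl)-5,5,8a-trimethyl-3-oxodecahydronaphthalen-1-yl]acetate
Product: 18 tert-butyl 2-[(1R,4aS,7S,8aS)-7-chloro-5,5,8a-trimethyl-2-methylidene-3-oxodecahydronaphthalen-1-yl]acetate
Conditions: aqueous formaldehyde (37 %), K2CO3, THF, 0 to 25 °C
Reagents that add atoms: formaldehyde C=O
Why: Horner–Wadsworth–Emmons olefination of the β-keto phosphonate with formaldehyde places the exocyclic methylene regiospecifically on C8, the carbon that kept its phosphonate in the key step.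

Step 13
Reactants: 18 tert-butyl 2-[(1R,4aS,7S,8aS)-7-chloro-5,5,8a-trimethyl-2-methylidene-3-oxodecahydronaphthalen-1-yl]acetate
Product: 19 tert-butyl 2-[(1R,3S,4aS,7S,8aS)-7-chloro-3-hydroxy-5,5,8a-trimethyl-2-methylidenedecahydronaphthalen-1-yl]acetate (7β-alcohol)
Conditions: NaBH4, CeCl3·7H2O, MeOH, −78 °C
Reagents that add atoms: none
Why: Luche reduction gives 1,2-reduction of the enone, and axial hydride attack from the α face of the chair should give the equatorial 7β-alcohol.

Step 14
Reactants: 19 tert-butyl 2-[(1R,3S,4aS,7S,8aS)-7-chloro-3-hydroxy-5,5,8a-trimethyl-2-methylidenedecahydronaphthalen-1-yl]acetate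
Product: 20 2-[(1R,3S,4aS,7S,8aS)-7-chloro-3-hydroxy-5,5,8a-trimethyl-2-methylidenedecahydronaphthalen-1-yl]acetaldehyde
Conditions: i-Bu2AlH (2.5 equiv), CH2Cl2, −78 °C; aqueous potassium sodium tartrate
Reagents that add atoms: none
Why: After the first equivalent has deprotonated the alcohol, diisobutylaluminium hydride adds once to the tert-butyl ester and the tetrahedral aluminate should survive at −78 °C, so that the C12 aldehyde is released only on work-up (partial ester reduction).

Step 15
Reactants: 20 2-[(1R,3S,4aS,7S,8aS)-7-chloro-3-hydroxy-5,5,8a-trimethyl-2-methylidenedecahydronaphthalen-1-yl]acetaldehyde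
Product: 21 2-[(1R,3S,4aS,7S,8aS)-3-(acetyloxy)-7-chloro-5,5,8a-trimethyl-2-methylidenedecahydronaphthalen-1-yl]acetaldehyde
Conditions: Ac2O, pyridine, DMAP (cat.), CH2Cl2, 0 °C
Reagents that add atoms: acetic anhydride CC(=O)OC(C)=O
Why: DMAP-catalysed acylation esterifies the only hydroxyl group, and doing so before the aldol reaction leaves the later C12 hydroxyl as the only free alcohol of the target.

Step 16
Reactants: 22 3-cyanopropanoic acid; 23 (4R)-4-benzyl-1,3-oxazolidin-2-one
Product: 25 4-[(4R)-4-benzyl-2-oxo-1,3-oxazolidin-3-yl]-4-oxobutanenitrile, via mixed pivalic anhydride 24 (not isolated)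
Conditions: pivaloyl chloride, Et3N, THF, −20 °C; then 23, LiCl, 25 °C
Reagents that add atoms: none
Why: N-Acylation of the oxazolidinone by the mixed pivalic anhydride, with lithium chloride and triethylamine activating the carbamate nitrogen, is the standard way to make the imides used in Evans aldol reactions.

Step 17
Reactants: 21 2-[(1R,3S,4aS,7S,8aS)-3-(acetyloxy)-7-chloro-5,5,8a-trimethyl-2-methylidenedecahydronaphthalen-1-yl]acetaldehyde; 25 4-[(4R)-4-benzyl-2-oxo-1,3-oxazolidin-3-yl]-4-oxobutanenitrile
Product: 27 (4R)-4-benzyl-3-[(2R,3S)-4-[(1R,3S,4aS,7S,8aS)-3-(acetyloxy)-7-chloro-5,5,8a-trimethyl-2-methylidenedecahydronaphthalen-1-yl]-2-(cyanomethyl)-3-hydroxybutanoyl]-1,3-oxazolidin-2-one, via Z boron enolate 26 (not isolated)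
Conditions: Bu2BOTf, i-Pr2NEt, CH2Cl2, −78 to 0 °C; then 21, −78 to 0 °C; pH 7 buffer, MeOH
Reagents that add atoms: none
Why: In the Evans syn-aldol reaction the Z boron enolate reacts through a chair-like Zimmerman–Traxler transition state in which the (R)-benzyl auxiliary shields one enolate face, which should set C12 as S and C13 as R irrespective of the remote stereocentres of the aldehyde.

Step 18
Reactants: 27 (4R)-4-benzyl-3-[(2R,3S)-4-[(1R,3S,4aS,7S,8aS)-3-(acetyloxy)-7-chloro-5,5,8a-trimethyl-2-methylidenedecahydronaphthalen-1-yl]-2-(cyanomethyl)-3-hydroxybutanoyl]-1,3-oxazolidin-2-one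
Product: 29 haterumaimide N, via primary amide 28 (not isolated)
Conditions: [PtH{(PMe2O)2H}(PMe2OH)] (5 mol %), EtOH/H2O (4:1), 80 °C
Reagents that add atoms: water O
Why: Platinum-catalysed nitrile hydration gives the primary amide under neutral conditions, and its nitrogen should then be acylated intramolecularly by the neighbouring N-acyl oxazolidinone (5-exo-trig), which closes the succinimide, expels the auxiliary and spares the acetate.

**Compound list**

1 | 2,6,6-trimethylcyclohex-2-ene-1,4-dione (4-oxoisophorone) | CC1=CC(=O)CC(C)(C)C1=O | starting material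
2 | (4R)-4-hydroxy-2,6,6-trimethylcyclohex-2-en-1-one | CC1=C[C@H](O)CC(C)(C)C1=O | intermediate
3 | (4S)-4-hydroxy-2,2,6-trimethylcyclohexan-1-one (both C6 epimers) | CC1C[C@H](O)CC(C)(C)C1=O | intermediate
4 | (4R)-4-chloro-2,2,6-trimethylcyclohexan-1-one (both C6 epimers) | CC1C[C@@H](Cl)CC(C)(C)C1=O | intermediate
5 | lithium (4R)-4-chloro-2,6,6-trimethylcyclohex-1-en-1-olate | [Li+].[O-]C1=C(C)C[C@@H](Cl)CC1(C)C | intermediate (not isolated)
6 | prop-2-en-1-yl (4R)-4-chloro-2,6,6-trimethylcyclohex-1-en-1-yl carbonate | C=CCOC(=O)OC1=C(C)C[C@@H](Cl)CC1(C)C | intermediate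
7 | (2S,4S)-4-chloro-2,6,6-trimethyl-2-(prop-2-en-1-yl)cyclohexan-1-one | O=C1C(C)(C)C[C@H](Cl)C[C@]1(C)CC=C | intermediate
8 | (2R,4S)-4-chloro-2,6,6-trimethyl-2-[(1E)-prop-1-en-1-yl]cyclohexan-1-one | O=C1C(C)(C)C[C@H](Cl)C[C@]1(C)/C=C/C | intermediate
9 | (2R,4S)-4-chloro-2,6,6-trimethyl-2-(5-methyl-1,2,4-trioxolan-3-yl)cyclohexan-1-one (secondary ozonide, ring centres unassigned) | O=C1C(C)(C)C[C@H](Cl)C[C@]1(C)C1OOC(C)O1 | intermediate (not isolated)
10 | (1R,5S)-5-chloro-1,3,3-trimethyl-2-oxocyclohexane-1-carbaldehyde | O=C1C(C)(C)C[C@H](Cl)C[C@]1(C)C=O | intermediate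
11 | (2R,4S)-4-chloro-2-(2,2-dibromoethenyl)-2,6,6-trimethylcyclohexan-1-one | O=C1C(C)(C)C[C@H](Cl)C[C@]1(C)C=C(Br)Br | intermediate
12 | {[(1R,5S)-5-chloro-1,3,3-trimethyl-2-oxocyclohexyl]ethynyl}lithium | O=C1C(C)(C)C[C@H](Cl)C[C@]1(C)C#C[Li] | intermediate (not isolated)
13 | tert-butyl 3-[(1R,5S)-5-chloro-1,3,3-trimethyl-2-oxocyclohexyl]prop-2-ynoate | O=C1C(C)(C)C[C@H](Cl)C[C@]1(C)C#CC(=O)OC(C)(C)C | intermediate
14 | tetraethyl (2-oxopropane-1,3-diyl)bis(phosphonate) | CCOP(=O)(OCC)CC(=O)CP(=O)(OCC)OCC | starting material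
15 | tert-butyl 3-[(1R,5S)-5-chloro-1,3,3-trimethyl-2-oxocyclohexyl]-4,6-bis(diethoxyphosphoryl)-5-oxohex-2-enoate (E/Z mixture, present as its sodium salt) | O=C1C(C)(C)C[C@H](Cl)C[C@]1(C)C(=CC(=O)OC(C)(C)C)C(P(=O)(OCC)OCC)C(=O)CP(=O)(OCC)OCC | intermediate (not isolated)
16 | tert-butyl 2-[(7S,8aS)-7-chloro-2-(diethoxyphosphoryl)-5,5,8a-trimethyl-3-oxo-3,5,6,7,8,8a-hexahydronaphthalen-1-yl]acetate | O=C1C=C2C(C)(C)C[C@H](Cl)C[C@]2(C)C(CC(=O)OC(C)(C)C)=C1P(=O)(OCC)OCC | intermediate
17 | tert-butyl 2-[(1R,4aS,7S,8aS)-7-chloro-2-(diethoxyphosphoryl)-5,5,8a-trimethyl-3-oxodecahydronaphthalen-1-yl]acetate (phosphonate-bearing carbon unassigned) | O=C1C[C@H]2C(C)(C)C[C@H](Cl)C[C@]2(C)[C@@H](CC(=O)OC(C)(C)C)C1P(=O)(OCC)OCC | intermediate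
18 | tert-butyl 2-[(1R,4aS,7S,8aS)-7-chloro-5,5,8a-trimethyl-2-methylidene-3-oxodecahydronaphthalen-1-yl]acetate | C=C1C(=O)C[C@H]2C(C)(C)C[C@H](Cl)C[C@]2(C)[C@H]1CC(=O)OC(C)(C)C | intermediate
19 | tert-butyl 2-[(1R,3S,4aS,7S,8aS)-7-chloro-3-hydroxy-5,5,8a-trimethyl-2-methylidenedecahydronaphthalen-1-yl]acetate | C=C1[C@@H](O)C[C@H]2C(C)(C)C[C@H](Cl)C[C@]2(C)[C@H]1CC(=O)OC(C)(C)C | intermediate
20 | 2-[(1R,3S,4aS,7S,8aS)-7-chloro-3-hydroxy-5,5,8a-trimethyl-2-methylidenedecahydronaphthalen-1-yl]acetaldehyde | C=C1[C@@H](O)C[C@H]2C(C)(C)C[C@H](Cl)C[C@]2(C)[C@H]1CC=O | intermediate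
21 | 2-[(1R,3S,4aS,7S,8aS)-3-(acetyloxy)-7-chloro-5,5,8a-trimethyl-2-methylidenedecahydronaphthalen-1-yl]acetaldehyde | C=C1[C@@H](OC(C)=O)C[C@H]2C(C)(C)C[C@H](Cl)C[C@]2(C)[C@H]1CC=O | intermediate
22 | 3-cyanopropanoic acid | N#CCCC(=O)O | starting material
23 | (4R)-4-benzyl-1,3-oxazolidin-2-one | O=C1N[C@H](Cc2ccccc2)CO1 | starting material
24 | 3-cyanopropanoic 2,2-dimethylpropanoic anhydride | N#CCCC(=O)OC(=O)C(C)(C)C | intermediate (not isolated)
25 | 4-[(4R)-4-benzyl-2-oxo-1,3-oxazolidin-3-yl]-4-oxobutanenitrile | N#CCCC(=O)N1C(=O)OC[C@H]1Cc1ccccc1 | intermediate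
26 | (Z)-dibutylboron enolate of 25 | N#CC/C=C(\OB(CCCC)CCCC)N1C(=O)OC[C@H]1Cc1ccccc1 | intermediate (not isolated)
27 | (4R)-4-benzyl-3-[(2R,3S)-4-[(1R,3S,4aS,7S,8aS)-3-(acetyloxy)-7-chloro-5,5,8a-trimethyl-2-methylidenedecahydronaphthalen-1-yl]-2-(cyanomethyl)-3-hydroxybutanoyl]-1,3-oxazolidin-2-one | C=C1[C@@H](OC(C)=O)C[C@H]2C(C)(C)C[C@H](Cl)C[C@]2(C)[C@H]1C[C@H](O)[C@@H](CC#N)C(=O)N1C(=O)OC[C@H]1Cc1ccccc1 | intermediate
28 | (4R)-4-benzyl-3-[(2R,3S)-4-[(1R,3S,4aS,7S,8aS)-3-(acetyloxy)-7-chloro-5,5,8a-trimethyl-2-methylidenedecahydronaphthalen-1-yl]-2-(2-amino-2-oxoethyl)-3-hydroxybutanoyl]-1,3-oxazolidin-2-one | C=C1[C@@H](OC(C)=O)C[C@H]2C(C)(C)C[C@H](Cl)C[C@]2(C)[C@H]1C[C@H](O)[C@@H](CC(N)=O)C(=O)N1C(=O)OC[C@H]1Cc1ccccc1 | intermediate (not isolated)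
29 | haterumaimide N, (3R)-3-[(1S)-2-[(1R,3S,4aS,7S,8aS)-3-(acetyloxy)-7-chloro-5,5,8a-trimethyl-2-methylidenedecahydronaphthalen-1-yl]-1-hydroxyethyl]pyrrolidine-2,5-dione | C=C1[C@@H](OC(C)=O)C[C@H]2C(C)(C)C[C@H](Cl)C[C@]2(C)[C@H]1C[C@H](O)[C@H]1CC(=O)NC1=O | target

**Count.** Total step count: 18. Longest linear sequence: 17 steps (steps 1–15, 17 and 18); step 16 is a one-step side branch.

**Steps most likely to fail**

Step 10. The phosphonate carbanion may fail to add to the C5 carbonyl, which sits between two quaternary carbons, so that the sequence stops at 15 or diverts to an enol lactone. The fallback sets out from 13 and comes back at 16. Conjugate addition of the sodium salt of commercial diethyl (2-oxopropyl)phosphonate to 13 (NaH, THF) would give the methyl ketone tert-butyl 3-[(1R,5S)-5-chloro-1,3,3-trimethyl-2-oxocyclohexyl]-4-(diethoxyphosphoryl)-5-oxohex-2-enoate F1. Ring B would then be closed by an amine-mediated intramolecular aldol condensation (pyrrolidine, AcOH, toluene, reflux with removal of water, Robinson-type second stage), in which an enamine of the methyl ketone attacks C5 and dehydration pulls the equilibrium to 16.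

Step 11. Hydrogen-atom transfer to the tetrasubstituted C8=C9 bond may stall, or hydrogen may be delivered to C9 or C5 with poor facial selectivity. The fallback sets out from 16 and comes back at 17: heterogeneous hydrogenation (H2, 5 atm, Pd/C, EtOAc), a surface-bound syn addition from the exposed α face in place of radical hydrogen transfer. This fallback makes no new compound (F0).

Step 5. The enolate carbon may displace the remote chloride intramolecularly during enolate generation or allylation, or the ligand may fail to override the C–Cl stereocentre. The fallback sets out from 3 and comes back at 7, and brings in the chloride only after the enolate chemistry: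
- Silylation of 3 (t-BuMe2SiCl, imidazole, DMF) would give (4S)-4-[(tert-butyldimethylsilyl)oxy]-2,2,6-trimethylcyclohexan-1-one F2.
- Enol carbonate formation as in step 4 would give prop-2-en-1-yl (4S)-4-[(tert-butyldimethylsilyl)oxy]-2,6,6-trimethylcyclohex-1-en-1-yl carbonate F3.
- The palladium-catalysed decarboxylative allylation of step 5 would give (2S,4R)-4-[(tert-butyldimethylsilyl)oxy]-2,6,6-trimethyl-2-(prop-2-en-1-yl)cyclohexan-1-one F4.
- Bu4NF in THF would free (2S,4R)-4-hydroxy-2,6,6-trimethyl-2-(prop-2-en-1-yl)cyclohexan-1-one F5.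
- The Appel-type chlorination of step 3 (PPh3, N-chlorosuccinimide, inversion) would then give 7.

**Further compounds**

F1 | step 10 | tert-butyl 3-[(1R,5S)-5-chloro-1,3,3-trimethyl-2-oxocyclohexyl]-4-(diethoxyphosphoryl)-5-oxohex-2-enoate | O=C1C(C)(C)C[C@H](Cl)C[C@]1(C)C(=CC(=O)OC(C)(C)C)C(P(=O)(OCC)OCC)C(C)=O
F0 | step 11 | none | none
F2 | step 5 | (4S)-4-[(tert-butyldimethylsilyl)oxy]-2,2,6-trimethylcyclohexan-1-one | CC1C[C@H](O[Si](C)(C)C(C)(C)C)CC(C)(C)C1=O
F3 | step 5 | prop-2-en-1-yl (4S)-4-[(tert-butyldimethylsilyl)oxy]-2,6,6-trimethylcyclohex-1-en-1-yl carbonate | C=CCOC(=O)OC1=C(C)C[C@H](O[Si](C)(C)C(C)(C)C)CC1(C)C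
F4 | step 5 | (2S,4R)-4-[(tert-butyldimethylsilyl)oxy]-2,6,6-trimethyl-2-(prop-2-en-1-yl)cyclohexan-1-one | O=C1C(C)(C)C[C@@H](O[Si](C)(C)C(C)(C)C)C[C@]1(C)CC=C
F5 | step 5 | (2S,4R)-4-hydroxy-2,6,6-trimethyl-2-(prop-2-en-1-yl)cyclohexan-1-one | O=C1C(C)(C)C[C@@H](O)C[C@]1(C)CC=C
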